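## The problem

Compound 13, 2,3-dibromo-6-(2,4-dibromophenoxy)phenol, is two benzene rings joined by one ether oxygen, from C2 of the phenolic ring A to C1' of ring B. There is no chain to build and no ring fusion. Ring A is substituted on four neighbouring carbons (aryloxy at C2, hydroxyl at C1, bromine at C6 and C5), and ring B carries bromine at C2' and C4'. The molecule has no stereocenter, so nothing has to be controlled by one centre in another and the task is purely regiochemical. Two things must be settled without ambiguity: which of the two adjacent oxygens of ring A becomes the diaryl ether, and where the four bromines sit. Brominating a hydroxylated diphenyl ether cannot give the pattern, because a free hydroxyl would direct bromine to its para position C4, which is unsubstituted in 13. Ring A therefore has to bring its two bromines with it and keep its hydroxyl masked to the end. The four aryl C–Br bonds exclude alkyllithium reagents, dissolving metals, hydrogenolysis and hot palladium or copper catalysis, and the oxygen to be arylated is hindered and electron-poor. The feature that opens a route is in ring B: the ether oxygen at C1' and the bromine at C2' are on adjacent carbons, as they would be after a nucleophile and an electrophile add across the triple bond of benzyne, and the bromine at C4' is para to that oxygen, where an electrophile prefers to go.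

## Retrosynthesis

**13 to 12.** The O–H of the phenol is traced back to the O–CH3 bond of methyl ether 12. Methyl is preferred to benzyl or silyl because it must survive fluoride, a phenoxide and aryne step, and bromine. Wedged between a bromine and the aryloxy group, it is also turned out of the ring plane and activates ring A only weakly. The skeleton of 12 is no simpler than that of 13, but it is the form in which the two oxygens of ring A are told apart. The forward step must cleave an alkyl aryl ether and leave the diaryl ether and four C–Br bonds alone.

**12 to 11.** The C4'–Br bond is cut next. It is the only C–Br bond that lies para to an oxygen on a ring with no second oxygen, so it is the one that electrophilic substitution can make. Cutting a ring A bromine instead would leave a position that no direct bromination reaches. Compound 11 has one bromine fewer, and its ring B shows only oxygen and an ortho bromine. The forward bromination must choose C4' of ring B over C5 of ring A and stop after one bromine.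

**11 to 5, 6 and 7.** The O–C1' and C2'–Br bonds are cut together. Cutting O–C1' alone would need a copper or palladium coupling of a hindered, electron-poor phenol with a 1,2-dihaloarene beside further C–Br bonds, or substitution on an unactivated ring. Cutting O–C2 on the ring A side would need a tetrasubstituted ring A electrophile. The double cut reduces ring B to benzyne 9, released from the silylaryl triflate 6. The oxygen partner becomes phenol 5, used as its cesium salt 8, and the bromine comes from carbon tetrabromide 7, with aryl anion 10 as the link between the two bond formations. All six carbons of ring B then come from a purchased reagent. The forward step must have 10 take bromine and not a proton.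

**5 to 3.** The free hydroxyl of 5 is traced to the formyl carbon of aldehyde 3, a C–O bond made from a C–C bond through formate 4. This is preferred to alkylating one hydroxyl of a free catechol, because the two oxygens never have to be distinguished from each other: one is the original phenol oxygen, already methylated, and the other is made from carbon. The precursor 3 differs from 5 by a single atom. The forward step needs the aryl group to migrate in preference to hydride.

**3 to 2.** The O–CH3 bond is cut, giving salicylaldehyde 2. No other cut is sensible here, and the forward step is a plain O-alkylation of an acidic, hydrogen-bonded phenol.

**2 to 1.** The aryl–CHO bond is cut, leading to 2,3-dibromophenol 1, which already holds both ring A bromines in the right relation to oxygen. C6 is the only free ortho position of 1, so an ortho-selective formylation has no choice of site. Ring A is thus fixed over three steps, none of which offers a regiochemical alternative.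

## Roads not taken

**Alternative 1:** The cut runs through ring A. C6 is removed as a one-carbon unit, so the C1–C6 and C5–C6 bonds are formed last and ring A begins as the five-membered bromo silyl enol ether A1, which already carries the ring B ether. In the forward direction, gem-dibromocyclopropanation of A1 under haloform–alkoxide conditions would be followed by opening of the cyclopropane with loss of bromide and the silyl group, giving the six-membered dibromoenone A2. A dehydrogenation would then have to deliver the phenol.
- **Merits:** The mechanism places the C1 oxygen and the C6 and C5 bromines side by side, and ring B could be bought with both bromines, so no late bromination is needed. The step count is comparable to the chosen plan.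
- **Weak points:** The bromine-bearing alkene of A1 is hindered and electron-depleted, so it is a poor carbene acceptor. A1 must come from a cyclopentanone that enolizes toward the brominated carbon and not toward the aryloxy-bearing one. The strongly basic medium threatens both the silyl enol ether and the aryloxy ketone. A2 is still one unsaturation short of an arene, and it can become aromatic without an oxidant by losing the ring B phenol, which would lead back to 1; the required dehydrogenation has to outrun this.
- **Comparison:** Alternative 1 is better in that it has no ring-selective bromination. The chosen plan sets against this that both rings stay aromatic throughout, that ring A regiochemistry is never in question, and that the ring B bromination is biased by the substrate.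

**Alternative 2:** Here ring B is built. The C1'–C2' and C5'–C6' bonds are cut, giving the ethynyl ether A3 of ring A and the dibromopyrone A4. In the forward direction, [4+2] cycloaddition of A3 across C3 and C6 of A4, followed by decarboxylative cycloreversion, would give A5, which is the same compound as 12.
- **Merits:** Both ring B bromines arrive in A4, so no bromination has to be steered between two rings. The polarization of the partners (nucleophilic terminal alkyne carbon, electrophilic C6 of the pyrone) favours the needed orientation. In this respect the alternative is better than the chosen plan.
- **Weak points:** A3 must be made from phenol 5, so the three steps to 5 are not saved. The usual route to aryl ethynyl ethers passes through a dichlorovinyl ether and two equivalents of an alkyllithium, which the vicinal dibromide of ring A would not survive. Aryl ynol ethers are thermally fragile, while alkyne–pyrone cycloadditions need heat. The reverse orientation would put the ring B bromines meta to oxygen and give an isomer that is hard to separate. A4 itself has to be prepared.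
- **Comparison:** The alternative is at least one step longer. The chosen plan must set an untested key step and one selective bromination against it, but it uses only purchased reagents for ring B and has a substrate bias and a protecting-group detour available for the bromination.

**Alternative 3:** Ring A is cut at C2–C3 and C5–C6, leading to the aryloxyacetone A6 and ethyl acrylate A7. In the forward direction an alkoxide base would take the aryloxy-bearing methylene of A6 into conjugate addition to A7 and the methyl carbon into Claisen condensation with the ester, closing the cyclohexane-1,3-dione A8.
- **Merits:** The feedstocks are the cheapest of all four plans, ring B is bought fully brominated, no aryne is needed, and every reaction type has precedent. On paper it is no longer than the chosen plan. In precedent it is the stronger plan.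
- **Weak points:** A8 has the right carbons but the wrong functions. One carbonyl (C5) must be exchanged for bromine, which means choosing between the two carbonyls of a vinylogous acid. C6 must be brominated once, and the ring must be dehydrogenated while an aryloxy group sits alpha to the remaining carbonyl and can leave on aromatization. The conjugate addition also has to occur once and at the more substituted carbon.
- **Comparison:** Three late steps in a row each carry a regiochemical or over-reaction question on a non-aromatic ring. The chosen plan concentrates its uncertainty in one step, for which a short fallback of known type exists, and has no regiochemical choice in ring A at all.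

Key step: step 4

Remark: 13 has no stereogenic element, so no step sets configuration; compounds 1, 6 and 7 are taken as purchased.

## Route

Step 1
Reactants: 1 2,3-dibromophenol
Product: 2 3,4-dibromo-2-hydroxybenzaldehyde
Conditions: MgCl2 (anhydrous), Et3N, (CH2O)n, MeCN, reflux
Reagents that add atoms: paraformaldehyde (as formaldehyde), C=O
Why: Magnesium-mediated ortho-formylation of a phenol; the magnesium-bound phenoxide delivers formaldehyde only to an ortho carbon, C6 is the single free one, and a second formaldehyde oxidizes the hydroxymethyl stage by hydride transfer. Ortho-halophenols are standard substrates.

Step 2
Reactants: 2 3,4-dibromo-2-hydroxybenzaldehyde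
Product: 3 3,4-dibromo-2-methoxybenzaldehyde
Conditions: MeI, K2CO3, DMF, rt to 40 °C
Reagents that add atoms: iodomethane, CI
Why: Williamson O-methylation; the phenol is acidic (ortho formyl and ortho bromine) and DMF breaks its hydrogen bond to the aldehyde, so the phenoxide alkylates cleanly on oxygen.

Step 3
Reactants: 3 3,4-dibromo-2-methoxybenzaldehyde
Product: 5 3,4-dibromo-2-methoxyphenol, via 3,4-dibromo-2-methoxyphenyl formate 4 (not isolated)
Conditions: mCPBA, CH2Cl2, rt to 40 °C; aq NaHCO3 wash; then K2CO3 (cat.), MeOH, rt
Reagents that add atoms: 3-chloroperoxybenzoic acid (mCPBA), OOC(=O)c1cccc(Cl)c1
Why: Baeyer–Villiger oxidation of an ortho-alkoxybenzaldehyde (Dakin-type); the ortho methoxy group should favour aryl over hydride migration in the Criegee intermediate, and the formate is cleaved by mild methanolysis that leaves the aryl bromides untouched.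

Step 4
Reactants: 5 3,4-dibromo-2-methoxyphenol; 6 2-(trimethylsilyl)phenyl trifluoromethanesulfonate; 7 carbon tetrabromide
Product: 11 1,2-dibromo-4-(2-bromophenoxy)-3-methoxybenzene, via cesium 3,4-dibromo-2-methoxyphenoxide 8 (not isolated), via benzyne 9 (not isolated), via cesium 2-(3,4-dibromo-2-methoxyphenoxy)phenide 10 (not isolated)
Conditions: CsOH·H2O, MeOH, then evaporation and azeotropic drying (PhMe, vacuum); then 6 (1.5 equiv, slow addition), 7 (3 equiv), CsF (3 equiv), 18-crown-6, THF, 0 °C to rt
Reagents that add atoms: none
Why: Proposed new method: fluoride attacks the silicon of 6 and triflate departs, releasing benzyne 9 slowly; the oxygen of cesium phenoxide 8 adds to 9 to give aryl anion 10, which attacks a bromine atom of 7 in a halophilic substitution, expelling tribromomethanide and leaving 11 with the new O–C1' and C2'–Br bonds. The closest known reaction types are three-component aryne couplings that join a heteroatom nucleophile and a bromine-transfer electrophile across the triple bond (bromothiolation) and the fluoride-induced O-arylation of phenols by ortho-silylaryl triflates; the untested element is pairing an aryloxide with bromine transfer. No ring closes and no stereocenter forms. The step needs 10 to take bromine and not hydrogen: the phenol is used as its dried cesium salt so that no O–H remains, THF replaces acetonitrile so that no acidic C–H solvent is present, and 7, among the fastest bromine donors toward aryl anions, is kept in excess. It also needs 8 to outcompete fluoride, bromide and tribromomethanide for 9, which a soluble, crown-ether-loosened cesium phenoxide at high concentration and slow addition of 6 should provide. Regiochemistry cannot go wrong because 9 is symmetrical, so oxygen and bromine must end on neighbouring carbons. The two bromines of ring A should be spectators, since an aryl bromide is a far poorer bromine donor than 7, and the methoxy group beside the phenoxide oxygen hinders a copper coupling much more than addition to an unhindered, strained triple bond.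

Step 5
Reactants: 11 1,2-dibromo-4-(2-bromophenoxy)-3-methoxybenzene
Product: 12 1,2-dibromo-4-(2,4-dibromophenoxy)-3-methoxybenzene
Conditions: Br2 (1.05 equiv), AcOH, rt to 40 °C
Reagents that add atoms: bromine, BrBr
Why: Electrophilic aromatic bromination; the ether oxygen directs to C4' of ring B, the ortho site C6' being more hindered. Ring A carries two deactivating bromines and a methoxy group twisted out of conjugation, so it should react more slowly.

Step 6
Reactants: 12 1,2-dibromo-4-(2,4-dibromophenoxy)-3-methoxybenzene
Product: 13 2,3-dibromo-6-(2,4-dibromophenoxy)phenol
Conditions: BBr3, CH2Cl2, −78 °C to rt; then H2O
Reagents that add atoms: none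
Why: Lewis acid cleavage of an aryl methyl ether; bromide attacks the methyl group of the boron-complexed ether, while the diaryl ether (no alkyl carbon to attack) and the aryl bromides are inert. This is the standard unmasking of methoxylated polybrominated diphenyl ethers.

## Compound list

1 | 2,3-dibromophenol | Oc1cccc(Br)c1Br | starting material
2 | 3,4-dibromo-2-hydroxybenzaldehyde | O=Cc1ccc(Br)c(Br)c1O | intermediate
3 | 3,4-dibromo-2-methoxybenzaldehyde | COc1c(C=O)ccc(Br)c1Br | intermediate
4 | 3,4-dibromo-2-methoxyphenyl formate | COc1c(OC=O)ccc(Br)c1Br | intermediate
5 | 3,4-dibromo-2-methoxyphenol | COc1c(O)ccc(Br)c1Br | intermediate
6 | 2-(trimethylsilyl)phenyl trifluoromethanesulfonate | C[Si](C)(C)c1ccccc1OS(=O)(=O)C(F)(F)F | starting material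
7 | carbon tetrabromide | BrC(Br)(Br)Br | starting material
8 | cesium 3,4-dibromo-2-methoxyphenoxide | [Cs+].[O-]c1ccc(Br)c(Br)c1OC | intermediate
9 | benzyne | C1#CC=CC=C1 | intermediate
10 | cesium 2-(3,4-dibromo-2-methoxyphenoxy)phenide | [Cs+].[c-]1ccccc1Oc1ccc(Br)c(Br)c1OC | intermediate
11 | 1,2-dibromo-4-(2-bromophenoxy)-3-methoxybenzene | COc1c(Oc2ccccc2Br)ccc(Br)c1Br | intermediate
12 | 1,2-dibromo-4-(2,4-dibromophenoxy)-3-methoxybenzene | COc1c(Oc2ccc(Br)cc2Br)ccc(Br)c1Br | intermediate
13 | 2,3-dibromo-6-(2,4-dibromophenoxy)phenol | Oc1c(Oc2ccc(Br)cc2Br)ccc(Br)c1Br | target

## Step count and least certain steps

Total steps: 6. Longest linear sequence: 6 steps (1 to 13); 6 and 7 enter at step 4 as purchased reagents.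

**Step 4 (key step).** The most likely failure is proton capture by anion 10 in place of bromine transfer, from traces of water or methanol left in 8, because an aryl anion is strongly basic. Two further losses are possible. Bromide or tribromomethanide may add to the aryne and start a chain that consumes 6 and 7, and tribromomethanide may break down to a carbene that attacks the phenoxide. The phenoxide is only a moderate nucleophile because of its two bromines, which makes this competition real.

The fallback uses known chemistry and gives up the aryne. It sets out from 5, which is O-arylated with bis(2,4-dibromophenyl)iodonium chloride F1 in aqueous NaOH and dioxane at reflux. F1 is made from 1,3-dibromobenzene and an iodosyl sulfate reagent in sulfuric acid and precipitated as the chloride. The phenoxide binds to trivalent iodine, and ligand coupling transfers a 2,4-dibromophenyl group to oxygen, releasing 2,4-dibromo-1-iodobenzene. This arylation of bromophenols is the established entry to polybrominated diphenyl ethers. It comes back to the route at 12, so step 5 is not needed.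

**Step 5.** What may go wrong is loss of ring selectivity: bromination at C5 of ring A, para to the methoxy group, or a second bromination of ring B at C6'. Ring B is itself deactivated by its ortho bromine and by the electron-poor aryloxy group, so the margin over ring A is smaller than in a simple diphenyl ether.

The fallback changes the order of events and the protecting group, and sets out from 11. Demethylation with BBr3 gives 2,3-dibromo-6-(2-bromophenoxy)phenol F2. Acetylation (Ac2O, pyridine) gives 2,3-dibromo-6-(2-bromophenoxy)phenyl acetate F3, in which the ring A oxygen is an ester oxygen and donates little. Bromination (Br2, AcOH) should then go cleanly to C4' and give 2,3-dibromo-6-(2,4-dibromophenoxy)phenyl acetate F4. Methanolysis (K2CO3, MeOH) comes back to the route at 13.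

**Step 3.** The risk is migration of hydride in place of the aryl group in the Criegee intermediate, which leads to over-oxidation to the benzoic acid. The methoxy group of 3 is twisted by its two neighbours and the two bromines lower the migratory aptitude of the ring.

The fallback removes the competing hydride altogether and sets out from 3. Addition of MeMgBr (THF, 0 °C, where aryl bromides do not exchange) gives 1-(3,4-dibromo-2-methoxyphenyl)ethan-1-ol F5, racemic, its stereocenter being destroyed in the next step. Oxidation with Dess–Martin periodinane gives 1-(3,4-dibromo-2-methoxyphenyl)ethan-1-one F6. Baeyer–Villiger oxidation (mCPBA, TFA, CH2Cl2), in which aryl migrates in preference to methyl, gives 3,4-dibromo-2-methoxyphenyl acetate F7. Methanolysis (K2CO3, MeOH) comes back to the route at 5.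

## Further compounds

F1 | step 4 | bis(2,4-dibromophenyl)iodonium chloride | [Cl-].Brc1ccc([I+]c2ccc(Br)cc2Br)c(Br)c1
F2 | step 5 | 2,3-dibromo-6-(2-bromophenoxy)phenol | Oc1c(Oc2ccccc2Br)ccc(Br)c1Br
F3 | step 5 | 2,3-dibromo-6-(2-bromophenoxy)phenyl acetate | CC(=O)Oc1c(Oc2ccccc2Br)ccc(Br)c1Br
F4 | step 5 | 2,3-dibromo-6-(2,4-dibromophenoxy)phenyl acetate | CC(=O)Oc1c(Oc2ccc(Br)cc2Br)ccc(Br)c1Br
F5 | step 3 | 1-(3,4-dibromo-2-methoxyphenyl)ethan-1-ol (racemic) | COc1c(C(C)O)ccc(Br)c1Br
F6 | step 3 | 1-(3,4-dibromo-2-methoxyphenyl)ethan-1-one | COc1c(C(C)=O)ccc(Br)c1Br
F7 | step 3 | 3,4-dibromo-2-methoxyphenyl acetate | COc1c(OC(C)=O)ccc(Br)c1Br
A1 | alternative 1 | {[2-bromo-5-(2,4-dibromophenoxy)cyclopent-1-en-1-yl]oxy}trimethylsilane (racemic) | C[Si](C)(C)OC1=C(Br)CCC1Oc1ccc(Br)cc1Br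
A2 | alternative 1 | 2,3-dibromo-6-(2,4-dibromophenoxy)cyclohex-2-en-1-one (racemic) | O=C1C(Br)=C(Br)CCC1Oc1ccc(Br)cc1Br
A3 | alternative 2 | 1,2-dibromo-4-(ethynyloxy)-3-methoxybenzene | COc1c(OC#C)ccc(Br)c1Br
A4 | alternative 2 | 3,5-dibromo-2H-pyran-2-one | O=C1OC=C(Br)C=C1Br
A5 | alternative 2 | 1,2-dibromo-4-(2,4-dibromophenoxy)-3-methoxybenzene (identical with 12) | COc1c(Oc2ccc(Br)cc2Br)ccc(Br)c1Br
A6 | alternative 3 | 1-(2,4-dibromophenoxy)propan-2-one | CC(=O)COc1ccc(Br)cc1Br
A7 | alternative 3 | ethyl acrylate | C=CC(=O)OCC
A8 | alternative 3 | 4-(2,4-dibromophenoxy)cyclohexane-1,3-dione (racemic) | O=C1CCC(Oc2ccc(Br)cc2Br)C(=O)C1
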